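**Plan**

1. Retrosynthesis: the three phenols are masked as methyl ethers (last cut: three O–CH3 bonds). The saturated bridge is then cut at C6–C7 (bridge carbons counted from ring B, the trioxygenated ring), after putting back a C6=C7 double bond, into two formyl carbons.
2. The open dialdehyde is cut further at C1=C2 of the six-carbon arm on ring B (Wittig), at the ring B C–O bond of the diaryl ether (Ullmann) and at the aryl–C(sp) bond of the eight-carbon arm on ring A (Sonogashira).
3. Forward: eight-carbon arm on ring A, then the diaryl ether, then the six-carbon arm on ring B, then saturation and adjustment to the dialdehyde. The only new ring, the 20-membered macrocycle (14 bridge carbons, the ether oxygen, C1 and C6 of ring B, C1, C6 and C5 of ring A), is closed next, followed by hydrogenation and demethylation.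
4. Enabling feature: C6 and C7 are plain methylene carbons in the middle of the heteroatom-free tetradecamethylene bridge. Both can therefore be brought in as aldehyde carbons of the same (electrophilic) polarity and joined reductively by electron transfer, and the ortho (ring B)/meta (ring A) diaryl ether hinge holds the two arms on one side.
5. Stereochemistry: the target has no stereocentre; alkene geometries made on the way are not controlled and are erased by hydrogenation.

Key step: step 7

**Route**

Step 1
Reactants: 1 3-bromo-5-methoxyphenol; 2 oct-7-yn-1-ol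
Product: 3 3-(8-hydroxyoct-1-yn-1-yl)-5-methoxyphenol
Conditions: PdCl2(PPh3)2 (3 mol%), CuI (5 mol%), Et3N/DMF, degassed, 75 °C
Reagents that add atoms: none
Why: Sonogashira coupling; the C–Br bond of 1 is meta to both oxygen substituents and so is not deactivated toward oxidative addition to zerovalent palladium, and the free phenol and alcohol are tolerated under amine base.

Step 2
Reactants: 3 3-(8-hydroxyoct-1-yn-1-yl)-5-methoxyphenol; 4 2-bromo-3,5-dimethoxybenzaldehyde
Product: 5 2-[3-(8-hydroxyoct-1-yn-1-yl)-5-methoxyphenoxy]-3,5-dimethoxybenzaldehyde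
Conditions: CuI (10 mol%), N,N-dimethylglycine hydrochloride (30 mol%), Cs2CO3 (2.5 equiv), 1,4-dioxane, 100 °C
Reagents that add atoms: none
Why: Ullmann-type copper-catalysed diaryl ether synthesis; the ortho-formyl group activates the C–Br bond of 4 despite the flanking methoxy group, and Cs2CO3 ionises only the phenol of 3, so the primary alcohol and the internal alkyne should stay untouched.

Step 3
Reactants: 5 2-[3-(8-hydroxyoct-1-yn-1-yl)-5-methoxyphenoxy]-3,5-dimethoxybenzaldehyde; 6 (4-carboxybutyl)triphenylphosphonium bromide
Product: 8 (5Z)-6-{2-[3-(8-hydroxyoct-1-yn-1-yl)-5-methoxyphenoxy]-3,5-dimethoxyphenyl}hex-5-enoic acid, via sodium 5-(triphenyl-λ5-phosphanylidene)pentanoate 7 (not isolated)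
Conditions: 6 (2.2 equiv), NaN(SiMe3)2 (4.4 equiv), THF, 0 °C; then 5, −78 °C → rt; aq. HCl work-up
Reagents that add atoms: none
Why: Wittig olefination with a non-stabilised carboxy ylide, which is not basic enough to be consumed by the free alcohol; lithium-free conditions should give mainly the Z alkene (some E isomer is expected alongside), and the geometry is irrelevant because the alkene is saturated in step 4.

Step 4
Reactants: 8 (5Z)-6-{2-[3-(8-hydroxyoct-1-yn-1-yl)-5-methoxyphenoxy]-3,5-dimethoxyphenyl}hex-5-enoic acid
Product: 9 6-{2-[3-(8-hydroxyoctyl)-5-methoxyphenoxy]-3,5-dimethoxyphenyl}hexanoic acid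
Conditions: H2 (1 atm), 10% Pd/C, EtOAc, rt
Reagents that add atoms: none
Why: Heterogeneous catalytic hydrogenation should saturate the aryl alkyne and the styrenyl alkene in one operation; aryl ethers, the acid and the alcohol are inert and there is no benzylic heteroatom to hydrogenolyse.

Step 5
Reactants: 9 6-{2-[3-(8-hydroxyoctyl)-5-methoxyphenoxy]-3,5-dimethoxyphenyl}hexanoic acid
Product: 10 6-{2-[3-(8-hydroxyoctyl)-5-methoxyphenoxy]-3,5-dimethoxyphenyl}hexan-1-ol
Conditions: LiAlH4 (3 equiv), THF, 0 °C → reflux; Fieser work-up
Reagents that add atoms: none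
Why: Hydride reduction of a carboxylic acid to the primary alcohol; nothing else in 9 is reducible by LiAlH4.

Step 6
Reactants: 10 6-{2-[3-(8-hydroxyoctyl)-5-methoxyphenoxy]-3,5-dimethoxyphenyl}hexan-1-ol
Product: 11 8-{3-[2,4-dimethoxy-6-(6-oxohexyl)phenoxy]-5-methoxyphenyl}octanal
Conditions: Dess–Martin periodinane (2.4 equiv), CH2Cl2, 0 °C → rt
Reagents that add atoms: none
Why: Dess–Martin oxidation should take both primary alcohols to aldehydes without over-oxidation, and with all phenols methylated the electron-rich rings offer no site for quinone formation.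

Step 7
Reactants: 11 8-{3-[2,4-dimethoxy-6-(6-oxohexyl)phenoxy]-5-methoxyphenyl}octanal
Product: 13 tri-O-methyl 20-membered macrocyclic alkene with an E C6=C7 double bond in the bridge, via titanium-bound macrocyclic 1,2-diolate 12 (not isolated)
Conditions: TiCl3(DME)1.5 (12 equiv), Zn–Cu couple (36 equiv), DME, reflux 3 h; then 11 in DME by syringe pump over 30 h (final ca. 5 mM), reflux 6 h more
Reagents that add atoms: none
Why: Low-valent titanium should transfer one electron to each formyl group, the two formerly electrophilic carbons couple carbon to carbon to give the titanium pinacolate 12, and at reflux the oxophilic metal removes both oxygen atoms to leave the C6=C7 alkene. The closest known reaction type is the intramolecular McMurry coupling of α,ω-dialdehydes to macrocyclic cycloalkenes, which tolerates ring sizes in this range. The 20-membered ring (14 bridge carbons, the ether oxygen, C1 and C6 of ring B, C1, C6 and C5 of ring A) closes end to end at the bridge midpoint, favoured by slow addition into dilute reagent and by the diaryl ether hinge, which directs the ortho arm of ring B and the meta arm of ring A to the same side. No stereocentre survives: the carbinol centres of 12 are transient, and the alkene geometry is not controlled (E should dominate in an unstrained large ring, Z alongside) and is erased in step 8. The step needs intramolecular over intermolecular coupling and chemoselectivity for the aldehydes; the first is secured by dilution, the second by the formyl groups being the only reducible functions, since the aryl methyl ethers and the diaryl ether are inert to low-valent titanium.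

Step 8
Reactants: 13 tri-O-methyl 20-membered macrocyclic alkene
Product: 14 tri-O-methyl ether of the target (saturated 20-membered macrocycle)
Conditions: H2 (1 atm), 10% Pd/C, EtOAc, rt
Reagents that add atoms: none
Why: Catalytic hydrogenation of an unhindered 1,2-disubstituted alkene; both geometric isomers of 13 should converge on the single saturated macrocycle.

Step 9
Reactants: 14 tri-O-methyl ether of the target
Product: 15 target macrocycle (CNP0173380.0)
Conditions: BBr3 (6 equiv), CH2Cl2, −78 °C → rt; then H2O, 0 °C
Reagents that add atoms: none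
Why: Lewis-acid demethylation of aryl methyl ethers with BBr3 (bromide attacks the methyl carbon of the boron-complexed ether); the diaryl ether survives because neither of its carbons can undergo substitution.

**Compound list**

1 | 3-bromo-5-methoxyphenol | COc1cc(O)cc(Br)c1 | starting material
2 | oct-7-yn-1-ol | OCCCCCCC#C | starting material
3 | 3-(8-hydroxyoct-1-yn-1-yl)-5-methoxyphenol | COc1cc(O)cc(C#CCCCCCCO)c1 | intermediate
4 | 2-bromo-3,5-dimethoxybenzaldehyde | COc1cc(OC)c(Br)c(C=O)c1 | starting material
5 | 2-[3-(8-hydroxyoct-1-yn-1-yl)-5-methoxyphenoxy]-3,5-dimethoxybenzaldehyde | COc1cc(OC)c(Oc2cc(OC)cc(C#CCCCCCCO)c2)c(C=O)c1 | intermediate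
6 | (4-carboxybutyl)triphenylphosphonium bromide | OC(=O)CCCC[P+](c1ccccc1)(c1ccccc1)c1ccccc1.[Br-] | starting material
7 | sodium 5-(triphenyl-λ5-phosphanylidene)pentanoate (ylide formed in the flask, not isolated) | [Na+].[O-]C(=O)CCCC=P(c1ccccc1)(c1ccccc1)c1ccccc1 | intermediate
8 | (5Z)-6-{2-[3-(8-hydroxyoct-1-yn-1-yl)-5-methoxyphenoxy]-3,5-dimethoxyphenyl}hex-5-enoic acid (Z drawn; some E isomer expected alongside) | COc1cc(OC)c(Oc2cc(OC)cc(C#CCCCCCCO)c2)c(/C=C\CCCC(O)=O)c1 | intermediate
9 | 6-{2-[3-(8-hydroxyoctyl)-5-methoxyphenoxy]-3,5-dimethoxyphenyl}hexanoic acid | COc1cc(OC)c(Oc2cc(OC)cc(CCCCCCCCO)c2)c(CCCCCC(O)=O)c1 | intermediate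
10 | 6-{2-[3-(8-hydroxyoctyl)-5-methoxyphenoxy]-3,5-dimethoxyphenyl}hexan-1-ol | COc1cc(OC)c(Oc2cc(OC)cc(CCCCCCCCO)c2)c(CCCCCCO)c1 | intermediate
11 | 8-{3-[2,4-dimethoxy-6-(6-oxohexyl)phenoxy]-5-methoxyphenyl}octanal | COc1cc(OC)c(Oc2cc(OC)cc(CCCCCCCC=O)c2)c(CCCCCC=O)c1 | intermediate
12 | titanium-bound macrocyclic 1,2-diolate at bridge C6 and C7 (not isolated; both relative configurations, drawn as the dianion without the metal) | COc1cc2cc(c1)Oc1c(OC)cc(OC)cc1CCCCCC([O-])C([O-])CCCCCCC2 | intermediate
13 | tri-O-methyl 20-membered macrocyclic alkene, C6=C7 in the bridge counted from ring B (E drawn; Z isomer expected alongside) | COc1cc2cc(c1)Oc1c(OC)cc(OC)cc1CCCCC/C=C/CCCCCCC2 | intermediate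
14 | tri-O-methyl ether of the target, saturated 20-membered diaryl ether macrocycle | COc1cc2cc(c1)Oc1c(OC)cc(OC)cc1CCCCCCCCCCCCCC2 | intermediate
15 | target macrocycle: ring A 3-hydroxy-5-alkylphenyl ether, ring B 2,4-dihydroxy-6-alkylphenyl ether, rings joined by the ether oxygen and a tetradecamethylene bridge | Oc1cc2cc(c1)Oc1c(O)cc(O)cc1CCCCCCCCCCCCCC2 | target

**Step count and risks**

Total step count: 9. Longest linear sequence: 9 steps (1 → 15).

Steps most likely to fail:

Step 7 (macrocyclisation). Intermolecular carbonyl coupling to oligomers, or arrest at the pinacol stage, could erode the ring closure. The fallback sets out from 11. Twofold Wittig methylenation (Ph3PCH3Br, KOtBu, THF, 0 °C) should give the diene 1-(hept-6-en-1-yl)-3,5-dimethoxy-2-[3-methoxy-5-(non-8-en-1-yl)phenoxy]benzene F1. Ring-closing olefin metathesis of F1 (second-generation Grubbs catalyst RuCl2(=CHPh)(PCy3)(H2IMes), CH2Cl2, 40 °C, ca. 1 mM) expels ethylene and closes the same C6=C7 double bond, so the route is rejoined at 13.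

Step 2 (diaryl ether). Oxidative addition at the C–Br bond flanked by formyl and methoxy groups may be slow, so that protodebromination and base-induced degradation of the aldehyde compete. The fallback reverses the roles of the two rings and sets out from 2. Sonogashira coupling of 2 with an excess of commercial 1,3-dibromo-5-methoxybenzene (PdCl2(PPh3)2, CuI, Et3N, 70 °C) should give 8-(3-bromo-5-methoxyphenyl)oct-7-yn-1-ol F2, an unhindered aryl bromide. The phenol partner 2-hydroxy-3,5-dimethoxybenzaldehyde F3 would come from commercial 2,4-dimethoxyphenol by magnesium-mediated ortho-formylation (MgCl2, Et3N, paraformaldehyde, MeCN, reflux). Copper-catalysed arylation of the hindered phenol F3 with F2 (CuI, picolinic acid, K3PO4, DMSO, 90 °C) then returns to the route at 5.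

Step 3 (six-carbon arm). Consumption of the ylide by the free hydroxyl group and slow addition to the aldehyde flanked by the aryloxy group could leave the olefination incomplete. The fallback sets out from 5 and replaces olefination by carbonyl addition and hydrogenolysis. Addition of [5-(tert-butyldimethylsilyloxy)pentyl]magnesium bromide (from commercial (5-bromopentyloxy)(tert-butyl)dimethylsilane and Mg; 2.5 equiv, THF, −20 °C → rt) should give the racemic benzylic alcohol 8-{3-[2-(6-{[tert-butyl(dimethyl)silyl]oxy}-1-hydroxyhexyl)-4,6-dimethoxyphenoxy]-5-methoxyphenyl}oct-7-yn-1-ol F4. Hydrogenation of F4 under acid (H2, 4 atm, 10% Pd/C, EtOH, catalytic HCl) should saturate the alkyne, hydrogenolyse the benzylic C–O bond and cleave the silyl ether. This returns to the route at diol 10 and bypasses 8 and 9.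

**Further compounds**

F1 | step 7 | 1-(hept-6-en-1-yl)-3,5-dimethoxy-2-[3-methoxy-5-(non-8-en-1-yl)phenoxy]benzene | COc1cc(OC)c(Oc2cc(OC)cc(CCCCCCCC=C)c2)c(CCCCCC=C)c1
F2 | step 2 | 8-(3-bromo-5-methoxyphenyl)oct-7-yn-1-ol | COc1cc(Br)cc(C#CCCCCCCO)c1
F3 | step 2 | 2-hydroxy-3,5-dimethoxybenzaldehyde | COc1cc(OC)c(O)c(C=O)c1
F4 | step 3 | 8-{3-[2-(6-{[tert-butyl(dimethyl)silyl]oxy}-1-hydroxyhexyl)-4,6-dimethoxyphenoxy]-5-methoxyphenyl}oct-7-yn-1-ol (racemic) | COc1cc(OC)c(Oc2cc(OC)cc(C#CCCCCCCO)c2)c(C(O)CCCCCO[Si](C)(C)C(C)(C)C)c1
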